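Retrosynthesis: the two C2–Br bonds are cut first (electrophilic bromination). Both pyrrole rings are then taken back to indolines, and in each half C3a–C7a and C4–C5 are cut together. N1–C7a (substitution on the diazine) and C3a≡C4 (aldehyde homologation) follow.
Enabling feature: in each benzo ring (C3a–C4–C5–C6–C7–C7a) the bromine on C5 lies para to the nitrogen-bearing C7a. C7a–C7–C6–C5 is therefore C3–C4–C5–C6 of a 3-amino-6-bromopyridazine, and C3a–C4 is an ethynyl group on C3, joined to the diazine through N1–C2–C3.
The C3–C3' bond is purchased as the central bond of tetraethyl ethane-1,1,2,2-tetracarboxylate. Its four ester arms are differentiated pairwise into two ethynyl and two aminomethyl groups.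
Forward order: acyclic diyne diamine, attachment of two diazines, N-acetylation, then one thermal step that closes both five-membered nitrogen rings and both benzene rings. Deacetylation, dehydrogenation and C2 bromination finish the target.
Stereochemistry: the target has no stereocentre. The sp3 centres C3 and C3' are carried as a meso/racemic mixture and vanish on aromatisation.

Key step: step 11

Assumption: the target is drawn without an axial descriptor, so no atropisomer about C3–C3' has to be controlled.

Step 1
Reactants: 1 tetraethyl ethane-1,1,2,2-tetracarboxylate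
Product: 2 2,3-bis(hydroxymethyl)butane-1,4-diol
Conditions: LiAlH4 (excess), THF, 0 °C → reflux; Na2SO4·10H2O quench, hot EtOH extraction of the salts
Reagents that add atoms: none
Why: Exhaustive LiAlH4 reduction of esters to primary alcohols turns the four ester arms into four CH2OH groups around the future C3–C3' bond, and no stereocentre arises because each methine carries two identical arms.

Step 2
Reactants: 2 2,3-bis(hydroxymethyl)butane-1,4-diol
Product: 3 2,2'-bis(4-methoxyphenyl)-5,5'-bi(1,3-dioxane)
Conditions: 4-MeOC6H4CH(OMe)2 (2.3 equiv), camphorsulfonic acid (cat.), DMF, 50 °C, reduced pressure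
Reagents that add atoms: 4-methoxybenzaldehyde dimethyl acetal, COc1ccc(cc1)C(OC)OC
Why: Acid-catalysed transacetalisation under thermodynamic control ties the two CH2OH arms of each methine into a six-membered 1,3-dioxane, which is favoured over the seven-membered ring that would bridge the two methines, and the cis/trans relation at the dioxane rings has no bearing on later steps.

Step 3
Reactants: 3 2,2'-bis(4-methoxyphenyl)-5,5'-bi(1,3-dioxane)
Product: 4 2,3-bis{[(4-methoxybenzyl)oxy]methyl}butane-1,4-diol (meso/racemic mixture)
Conditions: i-Bu2AlH (6 equiv), CH2Cl2, 0 °C → rt; aq potassium sodium tartrate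
Reagents that add atoms: none
Why: Reductive opening of a 4-methoxybenzylidene acetal by i-Bu2AlH leaves exactly one 4-methoxybenzyl (PMB) ether and one free alcohol on each methine, so the arms are differentiated pairwise, and the two stereocentres created here form without control as a meso/racemic mixture that is erased in step 13.

Step 4
Reactants: 4 2,3-bis{[(4-methoxybenzyl)oxy]methyl}butane-1,4-diol
Product: 5 2,3-bis{[(4-methoxybenzyl)oxy]methyl}butanedial (meso/racemic mixture)
Conditions: (COCl)2, DMSO, CH2Cl2, −78 °C; Et3N, −78 → 0 °C; used without chromatography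
Reagents that add atoms: none
Why: In the Swern oxidation both hydroxyls are converted to alkoxysulfonium ions before the base is added, so the 1,4-diol should reach the dialdehyde instead of collapsing through a lactol to a γ-lactone, and epimerisation next to the aldehydes is harmless.

Step 5
Reactants: 5 2,3-bis{[(4-methoxybenzyl)oxy]methyl}butanedial; 6 dimethyl (1-diazo-2-oxopropyl)phosphonate (Ohira–Bestmann reagent)
Product: 7 3,4-bis{[(4-methoxybenzyl)oxy]methyl}hexa-1,5-diyne (meso/racemic mixture)
Conditions: 6 (3 equiv), K2CO3 (4 equiv), MeOH, 0 °C → rt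
Reagents that add atoms: none
Why: The Ohira–Bestmann variant of the Seyferth–Gilbert homologation converts each aldehyde into a terminal alkyne under mild carbonate conditions that α-branched β-alkoxy aldehydes routinely tolerate, the added diazo carbon becoming C4 and C4' of the target.

Step 6
Reactants: 7 3,4-bis{[(4-methoxybenzyl)oxy]methyl}hexa-1,5-diyne
Product: 8 2,3-diethynylbutane-1,4-diol (meso/racemic mixture)
Conditions: DDQ (2.4 equiv), CH2Cl2/pH 7 buffer (10:1), 0 °C → rt
Reagents that add atoms: none
Why: Oxidative cleavage of PMB ethers by DDQ proceeds by hydride abstraction from the electron-rich benzylic position and leaves terminal alkynes untouched.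

Step 7
Reactants: 8 2,3-diethynylbutane-1,4-diol
Product: 9 2,3-diethynylbutane-1,4-diyl dimethanesulfonate (meso/racemic mixture)
Conditions: MsCl (2.5 equiv), Et3N, CH2Cl2, 0 °C
Reagents that add atoms: methanesulfonyl chloride, CS(=O)(=O)Cl
Why: Mesylation of primary alcohols is fast at 0 °C, so both hydroxyls should be capped before a monomesylate can close to a tetrahydrofuran.

Step 8
Reactants: 9 2,3-diethynylbutane-1,4-diyl dimethanesulfonate
Product: 12 2,3-diethynylbutane-1,4-diamine (meso/racemic mixture), via diazide 10 (not isolated), via bis(iminophosphorane) 11 (not isolated)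
Conditions: NaN3 (2.2 equiv), DMF, 45 °C; then PPh3, THF/H2O, rt → 45 °C, same flask; basic wash, then acid–base extraction
Reagents that add atoms: sodium azide, [Na+].[N-]=[N+]=[N-]
Why: SN2 displacement of the primary mesylates by the non-basic azide ion avoids elimination toward the enyne, and a Staudinger reduction in the same flask spares the alkynes and means that the nitrogen-rich diazide 10 is never concentrated.

Step 9
Reactants: 12 2,3-diethynylbutane-1,4-diamine; 13 3,6-dibromopyridazine
Product: 14 N1,N4-bis(6-bromopyridazin-3-yl)-2,3-diethynylbutane-1,4-diamine (meso/racemic mixture)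
Conditions: 13 (2.5 equiv), i-Pr2NEt, n-BuOH, 110 °C
Reagents that add atoms: none
Why: Nucleophilic aromatic substitution (addition–elimination) of a primary amine on 3,6-dibromopyridazine should stop after one bromide, because the amino group introduced deactivates the ring toward a second attack.

Step 10
Reactants: 14 N1,N4-bis(6-bromopyridazin-3-yl)-2,3-diethynylbutane-1,4-diamine
Product: 15 N,N'-(2,3-diethynylbutane-1,4-diyl)bis[N-(6-bromopyridazin-3-yl)acetamide] (meso/racemic mixture)
Conditions: Ac2O, DMAP (cat.), pyridine, 80 °C
Reagents that add atoms: acetic anhydride, CC(=O)OC(C)=O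
Why: DMAP-catalysed N-acylation of the secondary heteroarylamines installs the acetyl groups that withdraw the nitrogen lone pair from the diazine and twist the side chain over the ring face.

Step 11
Reactants: 15 N,N'-(2,3-diethynylbutane-1,4-diyl)bis[N-(6-bromopyridazin-3-yl)acetamide]
Product: 19 1,1'-diacetyl-5,5'-dibromo-3,3'-biindoline (meso/racemic mixture), via first bridged adduct 16 (not isolated), via mono-indoline 17 (not isolated), via second bridged adduct 18 (not isolated)
Conditions: 1,3,5-triisopropylbenzene (0.01 M, degassed), Ar, 195–200 °C, sealed vessel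
Reagents that add atoms: none
Why: Each N-acetylated 6-bromopyridazine serves as an electron-poor 4π component (C3 to C6) and its own terminal alkyne as the 2π partner in an inverse-electron-demand [4+2] cycloaddition; the bridged adducts 16 and 18 lose N2 by retro-[4+2] and aromatise irreversibly, the sequence passing through mono-indoline 17. The closest known reaction type is the intramolecular alkyne–1,2-diazine Diels–Alder synthesis of 1-acylindolines, run here twice within one molecule. Each five-membered nitrogen ring closes by C3a–C7a bond formation across the three-atom N1–C2–C3 tether (type 1 intramolecular cycloaddition, fused mode), and each benzene ring closes in the same event by C4–C5 bond formation and is completed by the N2 extrusion. No lasting stereocentre is created: the bridgeheads of 16 and 18 disappear with N2, and C3 and C3' are carried through unchanged as the meso/racemic mixture. Regiochemistry is enforced by the tether, which lets the inner alkyne carbon reach only the nitrogen-bearing diazine carbon and the terminal CH only the C–Br carbon, so bromine ends on C5; the nearer alkyne (five-membered closure) is preferred over the remote one (six-membered closure) on entropic grounds, and the acetyl groups both lower the diazine LUMO and turn the side chain over the ring face. The step also has to outrun the [3,3] shift of the hexa-1,5-diyne core, which is why it is run dilute at the lowest temperature that sustains N2 loss, helped by the two equivalent reacting pairs and the branched tether, and once 17 has formed the diyne motif no longer exists.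

Step 12
Reactants: 19 1,1'-diacetyl-5,5'-dibromo-3,3'-biindoline
Product: 20 5,5'-dibromo-3,3'-biindoline (meso/racemic mixture)
Conditions: 6 M aq HCl, 1,4-dioxane, reflux; aq NaOH work-up
Reagents that add atoms: none
Why: Acid hydrolysis of the N-aryl acetamides is standard for 1-acetylindolines and leaves the aryl bromides and the C3–C3' bond untouched.

Step 13
Reactants: 20 5,5'-dibromo-3,3'-biindoline
Product: 21 5,5'-dibromo-1H,1'H-3,3'-biindole
Conditions: DDQ (2.05 equiv), 1,4-dioxane, rt
Reagents that add atoms: none
Why: DDQ dehydrogenation of indolines runs by hydride abstraction from C2 and tautomerisation of the 3H-indole, the gain of pyrrole aromaticity drives both halves, and the two sp3 stereocentres disappear so that meso and racemic material converge on one compound.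

Step 14
Reactants: 21 5,5'-dibromo-1H,1'H-3,3'-biindole
Product: 22 rivularin-c (2,2',5,5'-tetrabromo-1H,1'H-3,3'-biindole)
Conditions: NBS (2.0 equiv), THF, −78 → 0 °C, dark
Reagents that add atoms: N-bromosuccinimide, O=C1CCC(=O)N1Br
Why: Electrophilic bromination of 3-substituted indoles with NBS goes to C2 (attack at C3 followed by bromine migration, or direct attack), which is the only free pyrrole position, while the C5 bromines deactivate the benzo rings against further substitution.

Compound list
1 | tetraethyl ethane-1,1,2,2-tetracarboxylate | CCOC(=O)C(C(=O)OCC)C(C(=O)OCC)C(=O)OCC | starting material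
2 | 2,3-bis(hydroxymethyl)butane-1,4-diol | OCC(CO)C(CO)CO | intermediate
3 | 2,2'-bis(4-methoxyphenyl)-5,5'-bi(1,3-dioxane) (all-equatorial isomer expected, ring stereochemistry irrelevant) | COc1ccc(cc1)C1OCC(CO1)C1COC(OC1)c1ccc(OC)cc1 | intermediate
4 | 2,3-bis{[(4-methoxybenzyl)oxy]methyl}butane-1,4-diol (meso/racemic mixture) | COc1ccc(COCC(CO)C(CO)COCc2ccc(OC)cc2)cc1 | intermediate
5 | 2,3-bis{[(4-methoxybenzyl)oxy]methyl}butanedial (meso/racemic mixture) | COc1ccc(COCC(C=O)C(C=O)COCc2ccc(OC)cc2)cc1 | intermediate
6 | dimethyl (1-diazo-2-oxopropyl)phosphonate | CC(=O)C(=[N+]=[N-])P(=O)(OC)OC | starting material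
7 | 3,4-bis{[(4-methoxybenzyl)oxy]methyl}hexa-1,5-diyne (meso/racemic mixture) | C#CC(COCc1ccc(OC)cc1)C(COCc1ccc(OC)cc1)C#C | intermediate
8 | 2,3-diethynylbutane-1,4-diol (meso/racemic mixture) | C#CC(CO)C(CO)C#C | intermediate
9 | 2,3-diethynylbutane-1,4-diyl dimethanesulfonate (meso/racemic mixture) | C#CC(COS(C)(=O)=O)C(COS(C)(=O)=O)C#C | intermediate
10 | 3,4-bis(azidomethyl)hexa-1,5-diyne (not isolated) | C#CC(CN=[N+]=[N-])C(CN=[N+]=[N-])C#C | intermediate
11 | 3,4-bis{[(triphenyl-λ5-phosphanylidene)amino]methyl}hexa-1,5-diyne (not isolated) | C#CC(CN=P(c1ccccc1)(c1ccccc1)c1ccccc1)C(CN=P(c1ccccc1)(c1ccccc1)c1ccccc1)C#C | intermediate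
12 | 2,3-diethynylbutane-1,4-diamine (meso/racemic mixture) | C#CC(CN)C(CN)C#C | intermediate
13 | 3,6-dibromopyridazine | Brc1ccc(Br)nn1 | starting material
14 | N1,N4-bis(6-bromopyridazin-3-yl)-2,3-diethynylbutane-1,4-diamine (meso/racemic mixture) | C#CC(CNc1ccc(Br)nn1)C(CNc1ccc(Br)nn1)C#C | intermediate
15 | N,N'-(2,3-diethynylbutane-1,4-diyl)bis[N-(6-bromopyridazin-3-yl)acetamide] (meso/racemic mixture) | C#CC(CN(C(C)=O)c1ccc(Br)nn1)C(CN(C(C)=O)c1ccc(Br)nn1)C#C | intermediate
16 | first bridged adduct: one half is a 2,3-diazabicyclo[2.2.2]octa-2,5,7-triene (bridgeheads are the former diazine C3 and C6) fused to the N-acetylpyrrolidine ring, the other half is unchanged (not isolated) | CC(=O)N1CC(C(CN(C(C)=O)c2ccc(Br)nn2)C#C)C2=CC3(Br)C=CC12N=N3 | intermediate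
17 | N-[2-(1-acetyl-5-bromoindolin-3-yl)but-3-yn-1-yl]-N-(6-bromopyridazin-3-yl)acetamide (not isolated) | CC(=O)N1CC(C(CN(C(C)=O)c2ccc(Br)nn2)C#C)c2cc(Br)ccc21 | intermediate
18 | second bridged adduct: 1-acetyl-5-bromoindolin-3-yl group on the pyrrolidine carbon of the second diazabicyclooctatriene (not isolated) | CC(=O)N1CC(C2CN(C(C)=O)C34C=CC(Br)(C=C23)N=N4)c2cc(Br)ccc21 | intermediate
19 | 1,1'-diacetyl-5,5'-dibromo-3,3'-biindoline (meso/racemic mixture) | CC(=O)N1CC(C2CN(C(C)=O)c3ccc(Br)cc23)c2cc(Br)ccc21 | intermediate
20 | 5,5'-dibromo-3,3'-biindoline (meso/racemic mixture) | Brc1ccc2NCC(C3CNc4ccc(Br)cc34)c2c1 | intermediate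
21 | 5,5'-dibromo-1H,1'H-3,3'-biindole | Brc1ccc2[nH]cc(-c3c[nH]c4ccc(Br)cc34)c2c1 | intermediate
22 | rivularin-c, 2,2',5,5'-tetrabromo-1H,1'H-3,3'-biindole | Brc1ccc2[nH]c(Br)c(-c3c(Br)[nH]c4ccc(Br)cc34)c2c1 | target

Total step count: 14. Longest linear sequence: 14 steps, from 1. Compounds 6 and 13 enter as purchased materials.

Steps most likely to fail

Step 11. The substrate may be consumed before the first cycloaddition takes place. Two processes compete at similar temperatures: a [3,3] sigmatropic shift of the hexa-1,5-diyne core and thermal oligomerisation of the terminal alkynes. The fallback sets out from 13 and returns at 21. It makes the C3–C3' bond after the cycloaddition, so that no 1,5-diyne is ever heated.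
- 13 is substituted with but-3-yn-1-amine (i-Pr2NEt, n-BuOH, 110 °C) to give 6-bromo-N-(but-3-yn-1-yl)pyridazin-3-amine F1.
- Acetylation (Ac2O, DMAP, pyridine) gives N-(6-bromopyridazin-3-yl)-N-(but-3-yn-1-yl)acetamide F2.
- Heating F2 in 1,3,5-triisopropylbenzene at 230 °C should give 1-acetyl-5-bromoindoline F3 by the same cycloaddition and N2 loss, which can now be run hotter.
- Acid hydrolysis gives 5-bromoindoline F4, and DDQ gives 5-bromo-1H-indole F5.
- Amine-catalysed addition of C3 of F5 to the ketone of 5-bromoisatin (Et2NH, EtOH) gives racemic 5-bromo-3-(5-bromo-1H-indol-3-yl)-3-hydroxyindolin-2-one F6.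
- BH3·THF removes both oxygens with aromatisation and delivers 21.

Step 5. In basic methanol the dialdehyde may lose its β-alkoxy groups by elimination. It may also be tied up as cyclic hemiacetals, so that only one of the two aldehydes is homologated. The fallback sets out from 5 and returns at 7. It replaces the diazophosphonate chemistry by a Corey–Fuchs sequence that is aprotic throughout.
- CBr4 and PPh3 in CH2Cl2 at 0 °C convert both aldehydes into dibromoalkenes, giving 1,1,6,6-tetrabromo-3,4-bis{[(4-methoxybenzyl)oxy]methyl}hexa-1,5-diene F7.
- n-BuLi (THF, −78 °C) followed by aqueous NH4Cl gives 7 by elimination, lithium–bromine exchange and protonation of the acetylides.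

Step 14. Bromination may run on to the benzo rings. The electron-rich biindole may instead be oxidised through 3-bromoindolenines that are trapped by traces of water. The acid- and light-sensitive N–H 2-bromoindole units may also degrade during isolation. The fallback sets out from 21 and returns at 22. It swaps electrophilic substitution for directed metalation.
- Boc2O and DMAP give di-tert-butyl 5,5'-dibromo-3,3'-biindole-1,1'-dicarboxylate F8.
- LiN(i-Pr)2 (THF, −78 °C) removes the C2 and C2' protons next to the carbamates without exchanging the aryl bromides.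
- BrCCl2CCl2Br traps the dianion as di-tert-butyl 2,2',5,5'-tetrabromo-3,3'-biindole-1,1'-dicarboxylate F9.
- K2CO3 in MeOH then cleaves the indole carbamates under non-acidic conditions to give 22.

Further compounds
F1 | step 11 | 6-bromo-N-(but-3-yn-1-yl)pyridazin-3-amine | C#CCCNc1ccc(Br)nn1
F2 | step 11 | N-(6-bromopyridazin-3-yl)-N-(but-3-yn-1-yl)acetamide | C#CCCN(C(C)=O)c1ccc(Br)nn1
F3 | step 11 | 1-acetyl-5-bromoindoline | CC(=O)N1CCc2cc(Br)ccc21
F4 | step 11 | 5-bromoindoline | Brc1ccc2NCCc2c1
F5 | step 11 | 5-bromo-1H-indole | Brc1ccc2[nH]ccc2c1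
F6 | step 11 | 5-bromo-3-(5-bromo-1H-indol-3-yl)-3-hydroxyindolin-2-one (racemic) | O=C1Nc2ccc(Br)cc2C1(O)c1c[nH]c2ccc(Br)cc12
F7 | step 5 | 1,1,6,6-tetrabromo-3,4-bis{[(4-methoxybenzyl)oxy]methyl}hexa-1,5-diene (meso/racemic mixture) | BrC(Br)=CC(COCc1ccc(OC)cc1)C(COCc1ccc(OC)cc1)C=C(Br)Br
F8 | step 14 | di-tert-butyl 5,5'-dibromo-3,3'-biindole-1,1'-dicarboxylate | CC(C)(C)OC(=O)n1cc(-c2cn(C(=O)OC(C)(C)C)c3ccc(Br)cc23)c2cc(Br)ccc21
F9 | step 14 | di-tert-butyl 2,2',5,5'-tetrabromo-3,3'-biindole-1,1'-dicarboxylate | CC(C)(C)OC(=O)n1c(Br)c(-c2c(Br)n(C(=O)OC(C)(C)C)c3ccc(Br)cc23)c2cc(Br)ccc21
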